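A direct plan would take methyl 3,5-dihydroxy-4-methoxybenzoate A1 down two branches: six operations to the o-silylaryl triflate A2, and one Claisen condensation to the β-keto ester A3.
Fluoride would release the aryne A4 from A2; the enolate of A3 would have to add through oxygen and then acylate the aryl anion, closing ring C to the flavone A5, which still lacks the C8 oxygen.
C8 of A5 would then be brominated to the 8-bromoflavone A6, the bromide exchanged for methoxide with copper, and the four benzyl ethers removed by hydrogenolysis.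
Weak point 1, the aryne/enolate annulation that closes ring C: acyclic β-keto esters normally C-arylate and insert the aryne into their Cα–C(=O) bond, so both branches meet in a step without precedent whose O- against C-selectivity is only hoped for.
Weak point 2, the run-up to A2 (benzylation, ester to alcohol to aldehyde to phenol, bromination, silyl shift and triflation): six operations of redox and protecting-group traffic that form no bond of the skeleton.
Weak point 3, the bromination and methoxide exchange at C8 of the finished flavone: two late steps for one methoxy group, with ring B as a competing bromination site and hot methoxide endangering the pyranone and the benzyl ethers.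

**Retrosynthetic overview**
- Last skeletal bond: C2–C1′. In chromone 9, C2–H is the only C–H of rings A and C (C3 bears OMe; C5, C6, C7 and C8 all bear oxygen), so C–H zincation there and Negishi coupling with the mirror-symmetric ring B bromide 13 attach ring B to a finished A–C bicycle.
- Ring C is closed before ring B arrives, from hydroxy ketone 7 and one carbon (DMF-DMA); ring A is a symmetric 2,4-dimethoxyphloroglucinol unit, so either ortho oxygen would give the same chromone.
- All five oxygens of ring A are in place before any ring is formed: C6-OMe, C7-O and C8-OMe come with 2,6-dimethoxyphenol, the C5 and C8a oxygens are added in two directions (dibromination, double C–O coupling), and the one C–H left takes the methoxyacetyl group.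
- The design therefore needs no aryne, raises no O- against C-arylation question, has no late oxygenation at C8 and no redox run-up; ring order: A (bought), then C, then B attached.

Key step: step 8

Remark: the zinc amide TMP2Zn·2MgCl2·2LiCl (TMP = 2,2,6,6-tetramethylpiperidide) is assumed to be used as a preformed THF solution.

Step 1
Reactants: 1 2,6-dimethoxyphenol
Product: 2 2-(benzyloxy)-1,3-dimethoxybenzene
Conditions: BnBr (1.1 equiv), K2CO3, acetone, reflux
Reagents that add atoms: benzyl bromide, BrCc1ccccc1
Why: Williamson ether synthesis on the only phenol; this benzyl group later uncovers the 7-OH.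

Step 2
Reactants: 2 2-(benzyloxy)-1,3-dimethoxybenzene
Product: 3 3-(benzyloxy)-1,5-dibromo-2,4-dimethoxybenzene
Conditions: NBS (2.1 equiv), MeCN, 0 °C → rt, dark
Reagents that add atoms: N-bromosuccinimide, O=C1CCC(=O)N1Br
Why: Electrophilic aromatic bromination in which the two coplanar methoxy groups direct to C4 and C6 (each ortho to one and para to the other), whereas C5 is para only to the central benzyloxy group that its two neighbours twist out of conjugation, the course known for 1,2,3-trimethoxybenzene.

Step 3
Reactants: 3 3-(benzyloxy)-1,5-dibromo-2,4-dimethoxybenzene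
Product: 4 1,3,5-tris(benzyloxy)-2,4-dimethoxybenzene
Conditions: BnOH (3 equiv), [Pd(allyl)Cl]2 (2 mol %), RockPhos (6 mol %), Cs2CO3 (3 equiv), toluene, 90 °C
Reagents that add atoms: benzyl alcohol, OCc1ccccc1
Why: Twofold palladium-catalysed C–O cross-coupling of an aryl bromide with a primary alcohol (Buchwald-type etherification), in which the bulky biaryl phosphine makes C–O reductive elimination faster than β-hydride elimination of the benzyloxide; each bromide has one free ortho position, and the product is mirror-symmetric with a single ring C–H left.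

Step 4
Reactants: 4 1,3,5-tris(benzyloxy)-2,4-dimethoxybenzene; 5 methoxyacetyl chloride
Product: 7 1-[4,6-bis(benzyloxy)-2-hydroxy-3,5-dimethoxyphenyl]-2-methoxyethan-1-one, via tris(benzyloxy) ketone 6 (not isolated)
Conditions: 5 (1.3 equiv), SnCl4 (1.3 equiv), CH2Cl2, −20 → 0 °C; water wash; crude material, BCl3 (1.1 equiv), CH2Cl2, −78 °C; MeOH quench
Reagents that add atoms: none
Why: Friedel–Crafts acylation at the only ring C–H of 4 (ortho to two benzyloxy groups and para to the third), then chelation-controlled cleavage by BCl3 of one benzyl ether ortho to the new ketone; the two ortho ethers are equivalent by symmetry, so only one phenol can form, and one equivalent of BCl3 held in the six-membered chelate should leave the remaining ethers alone.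

Step 5
Reactants: 7 1-[4,6-bis(benzyloxy)-2-hydroxy-3,5-dimethoxyphenyl]-2-methoxyethan-1-one
Product: 9 5,7-bis(benzyloxy)-3,6,8-trimethoxy-4H-chromen-4-one, via enaminone 8 (not isolated)
Conditions: DMF-DMA (3 equiv), toluene, 100 °C; evaporation; AcOH, 60 °C
Reagents that add atoms: N,N-dimethylformamide dimethyl acetal, COC(OC)N(C)C
Why: Condensation of the activated methylene with the amide acetal gives the enaminone, and the ortho phenol closes ring C by conjugate addition and loss of dimethylamine (6-endo-trig), the standard chromone synthesis from 2-hydroxyaryl ketones; C3 keeps its methoxy group and C2 is left as C–H for step 8.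

Step 6
Reactants: 10 2-methoxybenzene-1,3-diol
Product: 11 2-methoxy-1,3-phenylene bis(2,2-dimethylpropanoate)
Conditions: PivCl (2.3 equiv), Et3N (3 equiv), DMAP (5 mol %), CH2Cl2, 0 °C → rt
Reagents that add atoms: pivaloyl chloride, CC(C)(C)C(Cl)=O
Why: DMAP-catalysed O-acylation; pivalates are chosen because they carry no aromatic C–H that could compete in step 7 and should withstand CuBr2 and the organozinc of step 8.

Step 7
Reactants: 11 2-methoxy-1,3-phenylene bis(2,2-dimethylpropanoate)
Product: 13 5-bromo-2-methoxy-1,3-phenylene bis(2,2-dimethylpropanoate), via arylboronate 12 (not isolated)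
Conditions: [Ir(OMe)(cod)]2 (1.5 mol %), dtbpy (3 mol %), B2pin2 (1.0 equiv), THF, 80 °C; evaporation; CuBr2 (3 equiv), MeOH–H2O (1:1), 80 °C
Reagents that add atoms: copper dibromide, [Cu+2].[Br-].[Br-]
Why: Iridium-catalysed C–H borylation under steric control (C5–H is the only ring C–H without an ortho substituent) and bromodeboronation with CuBr2 in the same flask, the known one-pot meta-halogenation sequence; bromine is thereby placed para to the methoxy group, where electrophilic bromination would not put it.

Step 8
Reactants: 9 5,7-bis(benzyloxy)-3,6,8-trimethoxy-4H-chromen-4-one; 13 5-bromo-2-methoxy-1,3-phenylene bis(2,2-dimethylpropanoate)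
Product: 15 5-[5,7-bis(benzyloxy)-3,6,8-trimethoxy-4-oxo-4H-chromen-2-yl]-2-methoxy-1,3-phenylene bis(2,2-dimethylpropanoate), via bis(chromon-2-yl)zinc 14 (not isolated)
Conditions: 9, TMP2Zn·2MgCl2·2LiCl (0.6 equiv), THF, 25 °C; then 13 (1.1 equiv), Pd(OAc)2 (2 mol %), SPhos (4 mol %), 50 °C
Reagents that add atoms: none
Why: The hindered zinc amide, with its MgCl2 bound to the C4 carbonyl, removes the C2–H proton (acidified by O1 and by the 3-methoxy oxygen) to give the diorganozinc 14; oxidative addition of 13 to zerovalent palladium, transmetalation and reductive elimination then form the C2–C1′ bond. The closest known reaction type is the C2-zincation of chromones with this base followed by Negishi arylation to flavones. No ring is closed and no stereocentre is formed; ring C already exists and ring B arrives intact. The selectivity needed is the site of metalation, and the substrate secures it by leaving no alternative: C3 bears OMe and C5–C8 are all substituted, so C2–H is the only sp2 C–H of rings A and C, and the benzylic and methoxy C–H bonds are far too weakly acidic for a zinc amide. Zinc, unlike lithium or magnesium, should keep the C2 anion from adding to the C4 carbonyl of a second molecule or opening the pyranone, and it tolerates the pivalates, which meet the reagent only after the amide has been consumed. Bromide 13 is mirror-symmetric through C1′, so a single flavone can result.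

Step 9
Reactants: 15 5-[5,7-bis(benzyloxy)-3,6,8-trimethoxy-4-oxo-4H-chromen-2-yl]-2-methoxy-1,3-phenylene bis(2,2-dimethylpropanoate)
Product: 17 5,7-dihydroxy-2-(3,5-dihydroxy-4-methoxyphenyl)-3,6,8-trimethoxy-4H-chromen-4-one (5,7,3′,5′-tetrahydroxy-3,6,8,4′-tetramethoxyflavone), via bis(phenol) 16 (not isolated)
Conditions: K2CO3 (2.2 equiv), MeOH–THF, 40 °C, argon; AcOH to pH 6; Pd/C (10%), H2 (1 atm), rt
Reagents that add atoms: none
Why: Base-mediated methanolysis of the two aryl pivalates and then hydrogenolysis of the two aryl benzyl ethers; at one atmosphere the tetrasubstituted C2=C3 bond, the carbonyl group and the methyl ethers should not be reduced, and the last phenols are set free under neutral, reducing conditions.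

## Compound list

1 | 2,6-dimethoxyphenol | COc1cccc(OC)c1O | starting material
2 | 2-(benzyloxy)-1,3-dimethoxybenzene | COc1cccc(OC)c1OCc1ccccc1 | intermediate
3 | 3-(benzyloxy)-1,5-dibromo-2,4-dimethoxybenzene | COc1c(Br)cc(Br)c(OC)c1OCc1ccccc1 | intermediate
4 | 1,3,5-tris(benzyloxy)-2,4-dimethoxybenzene | COc1c(OCc2ccccc2)cc(OCc2ccccc2)c(OC)c1OCc1ccccc1 | intermediate
5 | methoxyacetyl chloride | COCC(Cl)=O | starting material
6 | 2-methoxy-1-[2,4,6-tris(benzyloxy)-3,5-dimethoxyphenyl]ethan-1-one | COCC(=O)c1c(OCc2ccccc2)c(OC)c(OCc2ccccc2)c(OC)c1OCc1ccccc1 | intermediate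
7 | 1-[4,6-bis(benzyloxy)-2-hydroxy-3,5-dimethoxyphenyl]-2-methoxyethan-1-one | COCC(=O)c1c(O)c(OC)c(OCc2ccccc2)c(OC)c1OCc1ccccc1 | intermediate
8 | (2Z)-1-[4,6-bis(benzyloxy)-2-hydroxy-3,5-dimethoxyphenyl]-3-(dimethylamino)-2-methoxyprop-2-en-1-one | CN(C)/C=C(\OC)C(=O)c1c(O)c(OC)c(OCc2ccccc2)c(OC)c1OCc1ccccc1 | intermediate
9 | 5,7-bis(benzyloxy)-3,6,8-trimethoxy-4H-chromen-4-one | COc1coc2c(OC)c(OCc3ccccc3)c(OC)c(OCc3ccccc3)c2c1=O | intermediate
10 | 2-methoxybenzene-1,3-diol | COc1c(O)cccc1O | starting material
11 | 2-methoxy-1,3-phenylene bis(2,2-dimethylpropanoate) | COc1c(OC(=O)C(C)(C)C)cccc1OC(=O)C(C)(C)C | intermediate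
12 | 2-methoxy-5-(4,4,5,5-tetramethyl-1,3,2-dioxaborolan-2-yl)-1,3-phenylene bis(2,2-dimethylpropanoate) | COc1c(OC(=O)C(C)(C)C)cc(B2OC(C)(C)C(C)(C)O2)cc1OC(=O)C(C)(C)C | intermediate
13 | 5-bromo-2-methoxy-1,3-phenylene bis(2,2-dimethylpropanoate) | COc1c(OC(=O)C(C)(C)C)cc(Br)cc1OC(=O)C(C)(C)C | intermediate
14 | bis[5,7-bis(benzyloxy)-3,6,8-trimethoxy-4-oxo-4H-chromen-2-yl]zinc (as its MgCl2/LiCl complex) | COc1c([Zn]c2oc3c(OC)c(OCc4ccccc4)c(OC)c(OCc4ccccc4)c3c(=O)c2OC)oc2c(OC)c(OCc3ccccc3)c(OC)c(OCc3ccccc3)c2c1=O | intermediate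
15 | 5-[5,7-bis(benzyloxy)-3,6,8-trimethoxy-4-oxo-4H-chromen-2-yl]-2-methoxy-1,3-phenylene bis(2,2-dimethylpropanoate) | COc1c(OC(=O)C(C)(C)C)cc(-c2oc3c(OC)c(OCc4ccccc4)c(OC)c(OCc4ccccc4)c3c(=O)c2OC)cc1OC(=O)C(C)(C)C | intermediate
16 | 5,7-bis(benzyloxy)-2-(3,5-dihydroxy-4-methoxyphenyl)-3,6,8-trimethoxy-4H-chromen-4-one | COc1c(O)cc(-c2oc3c(OC)c(OCc4ccccc4)c(OC)c(OCc4ccccc4)c3c(=O)c2OC)cc1O | intermediate
17 | 5,7-dihydroxy-2-(3,5-dihydroxy-4-methoxyphenyl)-3,6,8-trimethoxy-4H-chromen-4-one | COc1c(O)cc(-c2oc3c(OC)c(O)c(OC)c(O)c3c(=O)c2OC)cc1O | target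

Total step count: 9. Longest linear sequence: 7 steps (1–5, 8, 9).

**Steps most likely to fail**

Step 8. The zincation at C2–H, crowded by the 3-methoxy group, may be slow or incomplete, or the bulky diorganozinc may transmetalate sluggishly, so that protonation back to 9 and homocoupling win. The fallback sets out from 9 and 13 and returns at 15, with C2 reacting as an electrophile instead. Bromide 13 would be converted with magnesium turnings and LiCl (THF, 0 °C) into [4-methoxy-3,5-bis(pivaloyloxy)phenyl]magnesium bromide F1. With CuBr·SMe2 (10 mol %) and TMSCl (THF, −78 → 0 °C), F1 should add 1,4 to chromone 9 at C2 and be trapped as the racemic silyl enol ether 5-[5,7-bis(benzyloxy)-3,6,8-trimethoxy-4-(trimethylsilyloxy)-2H-chromen-2-yl]-2-methoxy-1,3-phenylene bis(2,2-dimethylpropanoate) F2. DDQ (dioxane, rt) would then remove the C2 hydride and the silyl group and restore the flavone 15.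

Step 3. β-Hydride elimination from the palladium benzyloxide may reduce the C–Br bonds, or the second coupling may stall on the increasingly electron-rich ring. The fallback sets out from 3 and returns at 4, building the C–O bonds by oxidation of C–B bonds and O-alkylation. Twofold Miyaura borylation (B2pin2, Pd(dppf)Cl2, KOAc, dioxane, 90 °C) would give 2,2′-[5-(benzyloxy)-4,6-dimethoxy-1,3-phenylene]bis(4,4,5,5-tetramethyl-1,3,2-dioxaborolane) F3. Oxidation (H2O2, NaOH, THF, 0 °C) would give 5-(benzyloxy)-4,6-dimethoxybenzene-1,3-diol F4, and benzylation (BnBr, K2CO3, DMF) would give 4.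

Step 4. The acylium ion may lose carbon monoxide before it attacks the crowded C–H, the Lewis acid may strip benzyl or methyl ethers, or BCl3 may cleave more than one ether. The fallback sets out from 4 and returns at 7, replacing the electrophilic acylation by a carbanion route. Bromination of the last C–H (NBS, MeCN) would give 1,3,5-tris(benzyloxy)-2-bromo-4,6-dimethoxybenzene F5. Bromine–lithium exchange (n-BuLi, THF, −78 °C) would give [2,4,6-tris(benzyloxy)-3,5-dimethoxyphenyl]lithium F6, which would be acylated with N,2-dimethoxy-N-methylacetamide to ketone 6. MgBr2·OEt2 (toluene–Et2O, 60 °C) would then remove one ortho benzyl group through the magnesium chelate and give 7.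

## Further compounds

F1 | step 8 | [4-methoxy-3,5-bis(pivaloyloxy)phenyl]magnesium bromide | COc1c(OC(=O)C(C)(C)C)cc([Mg]Br)cc1OC(=O)C(C)(C)C
F2 | step 8 | 5-[5,7-bis(benzyloxy)-3,6,8-trimethoxy-4-(trimethylsilyloxy)-2H-chromen-2-yl]-2-methoxy-1,3-phenylene bis(2,2-dimethylpropanoate) (racemic) | COC1=C(O[Si](C)(C)C)c2c(OCc3ccccc3)c(OC)c(OCc3ccccc3)c(OC)c2OC1c1cc(OC(=O)C(C)(C)C)c(OC)c(OC(=O)C(C)(C)C)c1
F3 | step 3 | 2,2′-[5-(benzyloxy)-4,6-dimethoxy-1,3-phenylene]bis(4,4,5,5-tetramethyl-1,3,2-dioxaborolane) | COc1c(B2OC(C)(C)C(C)(C)O2)cc(B2OC(C)(C)C(C)(C)O2)c(OC)c1OCc1ccccc1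
F4 | step 3 | 5-(benzyloxy)-4,6-dimethoxybenzene-1,3-diol | COc1c(O)cc(O)c(OC)c1OCc1ccccc1
F5 | step 4 | 1,3,5-tris(benzyloxy)-2-bromo-4,6-dimethoxybenzene | COc1c(OCc2ccccc2)c(Br)c(OCc2ccccc2)c(OC)c1OCc1ccccc1
F6 | step 4 | [2,4,6-tris(benzyloxy)-3,5-dimethoxyphenyl]lithium | [Li]c1c(OCc2ccccc2)c(OC)c(OCc2ccccc2)c(OC)c1OCc1ccccc1
A1 | direct plan | methyl 3,5-dihydroxy-4-methoxybenzoate | COC(=O)c1cc(O)c(OC)c(O)c1
A2 | direct plan | 3,5-bis(benzyloxy)-4-methoxy-2-(trimethylsilyl)phenyl trifluoromethanesulfonate | C[Si](C)(C)c1c(OS(=O)(=O)C(F)(F)F)cc(OCc2ccccc2)c(OC)c1OCc1ccccc1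
A3 | direct plan | methyl 3-[3,5-bis(benzyloxy)-4-methoxyphenyl]-2-methoxy-3-oxopropanoate (racemic) | COC(=O)C(OC)C(=O)c1cc(OCc2ccccc2)c(OC)c(OCc2ccccc2)c1
A4 | direct plan | 3,5-bis(benzyloxy)-4-methoxybenzyne | C1#CC(OCc2ccccc2)=C(OC)C(OCc2ccccc2)=C1
A5 | direct plan | 5,7-bis(benzyloxy)-2-[3,5-bis(benzyloxy)-4-methoxyphenyl]-3,6-dimethoxy-4H-chromen-4-one | COc1c(OCc2ccccc2)cc2oc(-c3cc(OCc4ccccc4)c(OC)c(OCc4ccccc4)c3)c(OC)c(=O)c2c1OCc1ccccc1
A6 | direct plan | 5,7-bis(benzyloxy)-2-[3,5-bis(benzyloxy)-4-methoxyphenyl]-8-bromo-3,6-dimethoxy-4H-chromen-4-one | COc1c(OCc2ccccc2)c(Br)c2oc(-c3cc(OCc4ccccc4)c(OC)c(OCc4ccccc4)c3)c(OC)c(=O)c2c1OCc1ccccc1
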